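**Retrosynthetic overview** (daucane numbering: C1 = CH3-bearing ring-fusion carbon, C2/C3 = the two CH2 of the cyclopentane, C4 = isopropyl carbinol carbon, C5 = ring-fusion CH, C6 = ester CH, C7, C8(CH3)=C9 and C10 = rest of the cycloheptene)
1. The salicylate is put on last, by acylating the C6 hydroxyl of the trans-fused diol with salicylic acid acetonide; the isopropyl group is added to a C4 ketone from the face anti to the angular CH3.
2. The cyclopentane is closed second, at C3–C4, by Rh-catalysed intramolecular hydroacylation. The enabling feature is the array C4(carbonyl)–C5(H)–C1(quaternary)–C2=C3, a 3,3-disubstituted 4-pentenal whose formyl and vinyl arms sit trans-diequatorial on the cycloheptene, so the aldehyde C–H adds across the vinyl group without any reagent atoms.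
3. The same γ,δ-unsaturated carbonyl array is a Claisen retron: a dianionic Ireland–Claisen rearrangement of a β-hydroxy ester forms C5–C1 and sets C5 and the quaternary C1 from the C6 carbinol.
4. The cycloheptene is closed first, by ring-closing metathesis at C8=C9 between the allyl group on C1 and the methallyl group on C6.
5. The only purchased stereocentre is C6, from ethyl (R)-4-chloro-3-hydroxybutanoate; ring order: seven-membered, then five-membered.

Key step: step 8

Remark: pent-1-en-4-yne, ethyl (R)-4-chloro-3-hydroxybutanoate and 2,2-dimethyl-4H-1,3-benzodioxin-4-one are taken as commercial, and the chlorohydrin is assumed to close to its epoxide under the Grignard conditions of step 2.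

**Route**

Step 1
Reactants: 1 pent-1-en-4-yne
Product: 3 (2E)-3-methylhexa-2,5-dien-1-ol, via alkenylalane 2 (not isolated)
Conditions: Me3Al (2 equiv), Cp2ZrCl2 (0.2 equiv), CH2Cl2, 0 °C → rt; n-BuLi (1 equiv), THF, −78 °C; (CH2O)n, −78 °C → rt
Reagents that add atoms: trimethylaluminium C[Al](C)C; paraformaldehyde (as formaldehyde) C=O
Why: Zr-catalysed carboalumination of a terminal alkyne (Negishi carboalumination) adds CH3 and Al syn with Al at the terminus, and hydroxymethylation of the derived alkenyl aluminate proceeds with retention, so the allyl group ends trans to CH2OH (E); the isolated terminal alkene is inert under these conditions.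

Step 2
Reactants: 4 ethyl (3R)-4-chloro-3-hydroxybutanoate
Product: 6 ethyl (3S)-3-hydroxy-5-methylhex-5-enoate, via epoxy ester 5 (not isolated)
Conditions: CH2=C(CH3)MgBr (3 equiv), CuI (10 mol%), THF, −40 → 0 °C; aq. NH4Cl
Reagents that add atoms: isopropenylmagnesium bromide CC(=C)[Mg]Br
Why: The first equivalent of Grignard reagent forms the chloro alkoxide, which closes to the terminal epoxide, and Cu-catalysed SN2 opening at the CH2 terminus (Grignard–epoxide opening) outruns attack on the ester at low temperature; no bond to the carbinol carbon is broken, so its configuration is kept (the descriptor changes from R to S only through the CIP priorities).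

Step 3
Reactants: 6 ethyl (3S)-3-hydroxy-5-methylhex-5-enoate; 3 (2E)-3-methylhexa-2,5-dien-1-ol
Product: 7 (2E)-3-methylhexa-2,5-dien-1-yl (3S)-3-hydroxy-5-methylhex-5-enoate
Conditions: 3 (1.1 equiv), distannoxane catalyst [Bu2Sn(NCS)OSnBu2(OH)]2 (2 mol%), toluene, 110 °C, EtOH distilled off
Reagents that add atoms: none
Why: Distannoxane-catalysed transesterification under neutral conditions, driven by removal of ethanol, exchanges the alkoxy group without touching the free β-hydroxyl, the alkenes or the stereocentre.

Step 4
Reactants: 7 (2E)-3-methylhexa-2,5-dien-1-yl (3S)-3-hydroxy-5-methylhex-5-enoate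
Product: 9 (2S,3S)-3-ethenyl-2-[(1S)-1-hydroxy-3-methylbut-3-en-1-yl]-3-methylhex-5-enoic acid, via dilithium ester dianion 8 (not isolated)
Conditions: LDA (2.2 equiv), THF, −78 °C → rt → 50 °C; aq. HCl
Reagents that add atoms: none
Why: Dianionic Ireland–Claisen rearrangement: Li chelation between the alkoxide and the enolate oxygen fixes the enolate geometry and blocks one face, so the chair [3,3] shift delivers the allyl terminus anti to the methallyl-bearing carbinol substituent (Fráter–Seebach sense, sets C5), while the (E)-alkene places the allyl branch pseudo-equatorial and CH3 pseudo-axial, which sets the quaternary C1.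

Step 5
Reactants: 9 (2S,3S)-3-ethenyl-2-[(1S)-1-hydroxy-3-methylbut-3-en-1-yl]-3-methylhex-5-enoic acid
Product: 10 (1S,2S,7S)-2-ethenyl-7-hydroxy-2,5-dimethylcyclohept-4-ene-1-carboxylic acid
Conditions: second-generation Grubbs catalyst (5 mol%), CH2Cl2 (5 mM), 40 °C
Reagents that add atoms: none
Why: Ring-closing olefin metathesis: the Ru carbene forms at the unhindered allyl terminus and closes onto the 1,1-disubstituted methallyl alkene to give the trisubstituted cycloheptene with loss of ethene, whereas the vinyl group on the quaternary carbon is too hindered to initiate and could only give a cyclobutene from that carbene.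

Step 6
Reactants: 10 (1S,2S,7S)-2-ethenyl-7-hydroxy-2,5-dimethylcyclohept-4-ene-1-carboxylic acid
Product: 11 (1S,6S,7R)-6-ethenyl-7-(hydroxymethyl)-3,6-dimethylcyclohept-3-en-1-ol
Conditions: LiAlH4, THF, 0 °C → reflux; Fieser work-up
Reagents that add atoms: none
Why: Hydride reduction of the carboxylic acid to the primary alcohol (LiAlH4 reduction) leaves the alkenes and all three stereocentres untouched (the descriptor at C5 changes only through the CIP priorities).

Step 7
Reactants: 11 (1S,6S,7R)-6-ethenyl-7-(hydroxymethyl)-3,6-dimethylcyclohept-3-en-1-ol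
Product: 12 (1S,2S,7S)-2-ethenyl-7-hydroxy-2,5-dimethylcyclohept-4-ene-1-carbaldehyde
Conditions: TEMPO (10 mol%), PhI(OAc)2 (1.1 equiv), CH2Cl2, rt
Reagents that add atoms: none
Why: The oxoammonium (TEMPO) oxidation is selective for the primary over the secondary alcohol and stops at the aldehyde under non-basic conditions, so C5 should not epimerise and the β-hydroxyl should not eliminate.

Step 8
Reactants: 12 (1S,2S,7S)-2-ethenyl-7-hydroxy-2,5-dimethylcyclohept-4-ene-1-carbaldehyde
Product: 13 (3aR,8S,8aS)-8-hydroxy-3a,6-dimethyl-3,3a,4,7,8,8a-hexahydroazulen-1(2H)-one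
Conditions: [Rh(dppe)]BF4 (5 mol%, from [Rh(nbd)(dppe)]BF4 and H2), degassed acetone, 25 → 50 °C
Reagents that add atoms: none
Why: Rh-catalysed intramolecular alkene hydroacylation: cationic Rh(I) inserts into the aldehyde C–H bond, the acyl rhodium hydride adds across the vinyl group with Rh at the terminal carbon to give a six-membered acyl–alkyl rhodacycle, and reductive elimination joins the former aldehyde carbon (C4) to the terminal vinyl carbon (C3). The closest known reaction type is the cyclisation of 2- and 3-substituted 4-pentenals, including 3,3-disubstituted ones, to cyclopentanones with [Rh(diphosphine)]+ catalysts. The cyclopentanone is closed in a formal 5-endo-trig sense through the six-membered rhodacycle, and it is trans-fused because the formyl group on C5 and the vinyl group on C1 are trans (diequatorial, gauche) on the cycloheptene. No new stereocentre is formed; the ring-fusion centres C1 and C5 are inherited from step 4, and the neutral conditions should avoid epimerisation at C5 and β-elimination of the C6 hydroxyl. The step needs chemoselectivity for the vinyl group over the ring alkene and cyclisation over decarbonylation: the C8=C9 alkene is trisubstituted and could only give a bridged ring, and the quaternary C1 provides gem-disubstitution and excludes alkene isomerisation.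

Step 9
Reactants: 13 (3aR,8S,8aS)-8-hydroxy-3a,6-dimethyl-3,3a,4,7,8,8a-hexahydroazulen-1(2H)-one
Product: 14 (3R,3aS,4S,8aR)-6,8a-dimethyl-3-(propan-2-yl)-1,2,3,3a,4,5,8,8a-octahydroazulene-3,4-diol
Conditions: i-PrMgCl (4 equiv), CeCl3·2LiCl (4 equiv), THF, −78 → 0 °C; aq. NH4Cl
Reagents that add atoms: isopropylmagnesium chloride CC(C)[Mg]Cl
Why: Organocerium 1,2-addition to an enolisable ketone: the first equivalent forms the C6 alkoxide, which lies close to the carbonyl plane and chelates the ketone oxygen, and the nucleophile should then attack C4 from the face of H5, anti to the angular CH3 on C1 (1,3 to the carbonyl), placing isopropyl cis to H5 and the new hydroxyl cis to CH3 as in the target.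

Step 10
Reactants: 14 (3R,3aS,4S,8aR)-6,8a-dimethyl-3-(propan-2-yl)-1,2,3,3a,4,5,8,8a-octahydroazulene-3,4-diol; 15 2,2-dimethyl-4H-1,3-benzodioxin-4-one
Product: 16 (3R,3aS,4S,8aR)-3-hydroxy-6,8a-dimethyl-3-(propan-2-yl)-1,2,3,3a,4,5,8,8a-octahydroazulen-4-yl 2-hydroxybenzoate
Conditions: NaHMDS (1.1 equiv), THF, 0 °C; 15 (1.2 equiv), 0 °C → rt; aq. NH4Cl
Reagents that add atoms: none
Why: Alkoxide acylation by ring opening of a benzodioxinone (salicylic acid acetonide): the secondary C6 alkoxide adds to the lactone carbonyl and loss of acetone gives the salicylate as its phenoxide, which is too weak a base to promote further acylation or acyl migration, while the tertiary C4 hydroxyl is too hindered to react.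

**Compound list**
1 | pent-1-en-4-yne | C=CCC#C | starting material
2 | dimethyl[(1E)-2-methylpenta-1,4-dien-1-yl]alane (formed in situ) | C=CC/C(C)=C/[Al](C)C | intermediate
3 | (2E)-3-methylhexa-2,5-dien-1-ol | C=CC/C(C)=C/CO | intermediate
4 | ethyl (3R)-4-chloro-3-hydroxybutanoate | CCOC(=O)C[C@@H](O)CCl | starting material
5 | ethyl 2-[(2R)-oxiran-2-yl]acetate (formed in situ) | CCOC(=O)C[C@@H]1CO1 | intermediate
6 | ethyl (3S)-3-hydroxy-5-methylhex-5-enoate | CCOC(=O)C[C@@H](O)CC(C)=C | intermediate
7 | (2E)-3-methylhexa-2,5-dien-1-yl (3S)-3-hydroxy-5-methylhex-5-enoate | C=CC/C(C)=C/COC(=O)C[C@@H](O)CC(C)=C | intermediate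
8 | dilithium alkoxide enolate of 7, enolate oxygen cis to the carbinol carbon (formed in situ) | C=CC/C(C)=C/CO/C(O[Li])=C/[C@@H](O[Li])CC(C)=C | intermediate
9 | (2S,3S)-3-ethenyl-2-[(1S)-1-hydroxy-3-methylbut-3-en-1-yl]-3-methylhex-5-enoic acid | C=CC[C@@]([C@H](C(=O)O)[C@@H](O)CC(C)=C)(C)C=C | intermediate
10 | (1S,2S,7S)-2-ethenyl-7-hydroxy-2,5-dimethylcyclohept-4-ene-1-carboxylic acid | CC1=CC[C@@](C)(C=C)[C@H](C(=O)O)[C@@H](O)C1 | intermediate
11 | (1S,6S,7R)-6-ethenyl-7-(hydroxymethyl)-3,6-dimethylcyclohept-3-en-1-ol | CC1=CC[C@@](C)(C=C)[C@H](CO)[C@@H](O)C1 | intermediate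
12 | (1S,2S,7S)-2-ethenyl-7-hydroxy-2,5-dimethylcyclohept-4-ene-1-carbaldehyde | CC1=CC[C@@](C)(C=C)[C@H](C=O)[C@@H](O)C1 | intermediate
13 | (3aR,8S,8aS)-8-hydroxy-3a,6-dimethyl-3,3a,4,7,8,8a-hexahydroazulen-1(2H)-one (trans-fused) | CC1=CC[C@@]2(C)CCC(=O)[C@@H]2[C@@H](O)C1 | intermediate
14 | (3R,3aS,4S,8aR)-6,8a-dimethyl-3-(propan-2-yl)-1,2,3,3a,4,5,8,8a-octahydroazulene-3,4-diol | CC1=CC[C@@]2(C)CC[C@@](O)(C(C)C)[C@@H]2[C@@H](O)C1 | intermediate
15 | 2,2-dimethyl-4H-1,3-benzodioxin-4-one (salicylic acid acetonide) | CC1(C)OC(=O)c2ccccc2O1 | starting material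
16 | (3R,3aS,4S,8aR)-3-hydroxy-6,8a-dimethyl-3-(propan-2-yl)-1,2,3,3a,4,5,8,8a-octahydroazulen-4-yl 2-hydroxybenzoate | CC1=CC[C@@]2(C)CC[C@@](O)(C(C)C)[C@@H]2[C@@H](OC(=O)c2ccccc2O)C1 | target

**Totals and risks**

Total step count: 10. Longest linear sequence: 9 steps (from 4 through steps 2–10 to 16).

Steps most likely to fail:

Step 8. The acyl rhodium hydride may decarbonylate (catalyst death as a rhodium carbonyl) before the hindered vinyl group inserts, or the trans-fused ring may close slowly. The fallback sets out from acid 10 and comes back at diol 14, replacing steps 6–9. Acid 10 is treated with excess isopropyllithium (carboxylate-to-ketone addition, TMSCl quench) to give the β-hydroxy isopropyl ketone F1. Rh-catalysed hydroboration of the vinyl group with catecholborane (alkene-selective in the presence of the ketone), followed by perborate oxidation, gives the primary alcohol F2. I2, PPh3 and imidazole convert it into the primary iodide F3. A SmI2/HMPA-mediated intramolecular ketone–iodide Barbier cyclisation then forms the same C3–C4 bond; samarium chelation between the ketone and C6 oxygens, and the preference of the isopropyl group to lie on the side of H5, should set C4 and deliver 14 directly.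

Step 4. The [3,3] shift onto the fully substituted alkene terminus may be sluggish, so that the ester dianion fragments (ketene formation) or the chair preference erodes. The fallback sets out from ester 7 and comes back at acid 9. Silylation of the hydroxyl (TESCl, imidazole) gives the triethylsilyl ether F4. Its (Z)-silyl ketene acetal (KHMDS, TMSCl present for in-situ trapping to outrun β-elimination, toluene–THF, −78 °C → rt) rearranges in the ordinary Ireland–Claisen manner to the silyl-protected acid F5. Facial control then rests on the non-chelated preference of the β-silyloxy stereocentre, and diastereomers would be separated at this stage. AcOH/H2O/THF removes the silyl group to give 9.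

Step 9. Enolisation or β-hydride reduction of the hindered α-branched cyclopentanone may outrun addition of the secondary nucleophile, and facial selectivity may be incomplete. The fallback sets out from ketone 13 and comes back at diol 14. The slimmer, β-hydrogen-free 2-propenylcerium reagent (isopropenylmagnesium bromide, CeCl3·2LiCl, THF, −78 °C) should add from the same face to give the isopropenyl diol F6. Homogeneous hydrogenation (H2, Wilkinson's catalyst, benzene, rt) should then reduce only the 1,1-disubstituted alkene and leave the trisubstituted ring alkene, giving 14.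

**Further compounds**
F1 | step 8 | 1-[(1S,2S,7S)-2-ethenyl-7-hydroxy-2,5-dimethylcyclohept-4-en-1-yl]-2-methylpropan-1-one | CC1=CC[C@@](C)(C=C)[C@H](C(=O)C(C)C)[C@@H](O)C1
F2 | step 8 | 1-[(1S,2S,7S)-7-hydroxy-2-(2-hydroxyethyl)-2,5-dimethylcyclohept-4-en-1-yl]-2-methylpropan-1-one | CC1=CC[C@@](C)(CCO)[C@H](C(=O)C(C)C)[C@@H](O)C1
F3 | step 8 | 1-[(1S,2S,7S)-7-hydroxy-2-(2-iodoethyl)-2,5-dimethylcyclohept-4-en-1-yl]-2-methylpropan-1-one | CC1=CC[C@@](C)(CCI)[C@H](C(=O)C(C)C)[C@@H](O)C1
F4 | step 4 | (2E)-3-methylhexa-2,5-dien-1-yl (3S)-5-methyl-3-[(triethylsilyl)oxy]hex-5-enoate | C=CC/C(C)=C/COC(=O)C[C@@H](O[Si](CC)(CC)CC)CC(C)=C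
F5 | step 4 | (2S,3S)-3-ethenyl-3-methyl-2-{(1S)-3-methyl-1-[(triethylsilyl)oxy]but-3-en-1-yl}hex-5-enoic acid | C=CC[C@@]([C@H](C(=O)O)[C@@H](O[Si](CC)(CC)CC)CC(C)=C)(C)C=C
F6 | step 9 | (3S,3aS,4S,8aR)-6,8a-dimethyl-3-(prop-1-en-2-yl)-1,2,3,3a,4,5,8,8a-octahydroazulene-3,4-diol | CC1=CC[C@@]2(C)CC[C@@](O)(C(C)=C)[C@@H]2[C@@H](O)C1
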